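Remark on the chemistry: mapping the aniline onto the indole puts aniline C4 and C5 at indole C5 and C6, so the 4,5-dibromo-2-nitroaryl series is the one required and the structures are used unchanged on that basis. Compound 3 is written as the free keto aldehyde and 4 as its gem-diol hydrate, the form expected from aqueous dioxane.

## Structural features

The target is an indole: a benzene ring fused through C3a–C7a to a pyrrole ring, with methyl on N1, bromine on C2, a formyl group on C3 and bromines on the neighbouring benzo carbons C5 and C6. It has no stereocenter, so the whole problem is regiochemical. The fragile elements are the aldehyde, the C2–Br bond (with the C3 formyl group it forms a β-bromo enal open to addition–elimination by nucleophiles) and the aryl C–Br bonds, which exclude organolithium reagents and zerovalent palladium late in the route. The real difficulty is the C2 bromine: once C3 carries the formyl group, C2 is deactivated towards electrophilic bromination, and C2 metalation would compete with halogen–metal exchange at C5 and C6. Electrophilic bromination of the benzo ring would not single out C5 and C6 either, so these two bromines are best brought in with the starting arene. The key step exploits the fact that C2 is bonded to both N1 and bromine while C3 carries C3a and the formyl carbon. C2 can therefore be the CBr2 terminus of a gem-dibromoalkene, and closure of N1–C2 by loss of one bromide leaves the other in place.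

## Logic of the disconnections

12 to 10 (through 11): the N1–CH3 bond and the formyl C=O are cut, the latter going back to two C–OMe bonds. The aldehyde is kept masked while base is present, because a free 3-formyl group would activate C2–Br towards nucleophiles, and the methyl group is added only after ring closure because a primary aniline is cheaper to reach than its N-methyl derivative. The gain is an N–H indole whose C2, C3, C5 and C6 substituents are all set. The demand is that N-alkylation outruns loss of methoxide from the indolyl anion, and that the unmasking acid is mild enough to leave C2–Br alone.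

10 to 9: the N1–C2 bond is cut. This is the only ring-forming bond of the route and it turns the bicyclic heteroarene into a monocyclic aniline with an ortho gem-dibromoalkene. The cut is made here because one ring closure then delivers the C2 bromine and the C3 formyl carbon together. The demand is reaction at a vinylic C–Br bond in preference to two aryl C–Br bonds, and only once.

9 to 8: the amine is traced to a nitro group. A free amine would not survive the olefination reagent, and beside an aldehyde equivalent it could close a ring in the wrong sense. The gain is a nitrogen function that is inert through the carbon-skeleton steps. The demand is a reduction that spares four C–Br bonds, the alkene and the acetal.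

8 to 6 and 7: the C2=C3 double bond is cut. 7 supplies C2 with both bromines, and 6 supplies C3 as a ketone carbon already bearing the aryl ring and the masked formyl carbon. The alkene has two identical bromines on one terminus, so no alkene geometry has to be controlled. The demand is olefination of a hindered ketone, which is helped by the activating acetal and the electron-poor aryl ring.

6 to 4 and 5, then 4 through 3 to 2: the two C–OMe bonds are cut and the oxidation level of the former methyl carbon is lowered. The acetal is needed because the aldehyde carbon must stay inert towards the olefination and towards the later amine. The gain is a simple aryl methyl ketone. The demands are oxidation that stops at the aldehyde level and acetalisation of the aldehyde only.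

2 to 1: the aryl C–N bond is cut. 1 already carries both benzo bromines in the correct 1,2-relationship and an acetyl group that becomes C3 and the formyl carbon. The demand is nitration at the position ortho to acetyl and para to the 3-bromine.

## Other disconnections considered

Alternative 1: The cut removes three bonds of the benzo ring, C4–C5, C6–C7 and C3a–C7a. It leads to the ynamide diyne A1, N-(but-3-yn-1-yl)-N-ethynyl-4-methylbenzenesulfonamide, and to A2, bis(trimethylsilyl)acetylene. In the forward direction CpCo(CO)2 would join them in a [2+2+2] cycloaddition to A3, 1-tosyl-5,6-bis(trimethylsilyl)indoline, closing the benzene ring and the nitrogen ring together. Ipso-bromodesilylation would then give A4, 5,6-dibromo-1-tosylindoline.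
- In its favour: it is convergent, the bulky A2 does not trimerise with itself, and the two silyl groups mark C5 and C6 with no regiochemical doubt.
- Against it here: A3 has the wrong oxidation level, a sulfonyl group on nitrogen and nothing on C2 or C3. After A4 the route still needs detosylation, dehydrogenation, N-methylation, C3 formylation and C2 bromination, and the last of these is the hard problem named above. The second bromodesilylation, ortho to a new bromine, may compete with protodesilylation.
- Comparison: on certainty of the C5/C6 pattern and on bonds formed per step this alternative is the better one. On the pyrrole substituents the chosen plan is better, because C2–Br and the formyl carbon arise in the ring closure. Mechanistically it is a metallacycle-based cycloaddition against a single C–N reductive elimination. In step count it would run to about ten against seven.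

Alternative 2: The cut is the C5–C6 bond, with HBr added back across it. It leads to A5, 3-[(E)-2-bromovinyl]-2-(2,2-dibromovinyl)-1-methylpyrrole. Heating would close A5 by disrotatory 6π-electrocyclization to A6, 5,6,6-tribromo-1-methyl-5,6-dihydroindole. A6 would lose HBr to give A7, 5,6-dibromo-1-methylindole.
- In its favour: the bromine positions are fixed by the two vinyl bromide arms, no metal is needed, and aromatisation drives the sequence.
- Against it here: the central double bond of the triene is the pyrrole C2=C3 bond, so pyrrole aromaticity is lost in A6, and one bromine of the CBr2 terminus must point inward. Both raise the barrier, and the temperature then needed threatens the vinyl bromides. A5 requires two different olefinations on a differentiated pyrrole dialdehyde. A7 still lacks the C3 formyl group and the C2 bromine.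
- Comparison: on certainty of the benzo bromines and on freedom from metals it is the equal or the better of the chosen plan. On the C2 bromine it is worse, since formylation of A7 would lead to A10 and the same unsolved C2 bromination as in Alternative 3. Mechanistically it is a pericyclic closure plus elimination against a copper-mediated coupling. Step count would be about eight, no shorter than the chosen seven.

Alternative 3: The cut is C3–C3a. It leads to the enaminal A9, (E)-3-[(3,4-dibromophenyl)(methyl)amino]prop-2-enal, which would come from A8, 3,4-dibromo-N-methylaniline, and a three-carbon formylvinyl donor. Constant-current anodic oxidation of A9 in an undivided cell would form C3–C3a and give A10, 5,6-dibromo-1-methylindole-3-carbaldehyde, with hydrogen evolved at the cathode.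
- In its favour: N-methyl, formyl and both benzo bromines are in place after two steps, and no chemical oxidant is used.
- Against it here: the ring to be attacked is deactivated by two bromines. Closure at the other ortho carbon, next to bromine, would misplace the bromines. Cathodic cleavage of C–Br bonds is possible in an undivided cell. A10 still lacks the C2 bromine, and that bromination is the step for which no dependable method is at hand.
- Comparison: in step economy (about four steps) and in avoidance of stoichiometric oxidants and of a nitration it is clearly the better one. In certainty of the final substitution pattern the chosen plan is better, because it never has to functionalise C2 of a 3-formylindole. Mechanistically it is a radical-cation C–C closure whose regiochemistry rests on sterics, against a closure that has only one possible outcome.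

Key step: step 6

## Route

Step 1
Reactants: 1 3,4-dibromoacetophenone
Product: 2 1-(4,5-dibromo-2-nitrophenyl)ethan-1-one
Conditions: fuming HNO3, conc. H2SO4, −10 to 0 °C
Reagents that add atoms: nitric acid, O[N+](=O)[O-]
Why: Electrophilic aromatic nitration; the free position para to the 3-bromine and ortho to acetyl is the one activated by halogen lone-pair donation, the position between acetyl and bromine is shielded, and low temperature limits side-chain oxidation.

Step 2
Reactants: 2 1-(4,5-dibromo-2-nitrophenyl)ethan-1-one
Product: 4 1-(4,5-dibromo-2-nitrophenyl)-2,2-dihydroxyethan-1-one, via free arylglyoxal 3 (not isolated)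
Conditions: SeO2, 1,4-dioxane/H2O, 100 °C; crystallised from water
Reagents that add atoms: selenium dioxide, O=[Se]=O; water, O
Why: Riley oxidation of the enolisable methyl ketone (ene reaction of the enol, [2,3]-shift, loss of selenium) gives the keto aldehyde, which is hydrated in the aqueous medium; nitro and aryl bromide groups are inert.

Step 3
Reactants: 4 1-(4,5-dibromo-2-nitrophenyl)-2,2-dihydroxyethan-1-one; 5 trimethyl orthoformate
Product: 6 1-(4,5-dibromo-2-nitrophenyl)-2,2-dimethoxyethan-1-one
Conditions: HC(OMe)3, TsOH·H2O (cat.), MeOH, 50 °C
Reagents that add atoms: none
Why: Acid-catalysed acetalisation with the orthoformate as methoxy source and water scavenger; the aldehyde carbon is far more electrophilic and less hindered than the ketone beside the ortho-nitroaryl ring, so only the aldehyde should be converted.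

Step 4
Reactants: 6 1-(4,5-dibromo-2-nitrophenyl)-2,2-dimethoxyethan-1-one; 7 carbon tetrabromide
Product: 8 1,2-dibromo-4-(1,1-dibromo-3,3-dimethoxyprop-1-en-2-yl)-5-nitrobenzene
Conditions: CBr4, P(OiPr)3, CH2Cl2, 0 °C to rt
Reagents that add atoms: none
Why: Ramirez gem-dibromo-olefination in its triisopropyl phosphite (Horner–Wadsworth–Emmons-type) variant, the version suited to ketones; the carbonyl is activated by the adjacent acetal and the electron-poor aryl ring, and nitro group and acetal are untouched at room temperature.

Step 5
Reactants: 8 1,2-dibromo-4-(1,1-dibromo-3,3-dimethoxyprop-1-en-2-yl)-5-nitrobenzene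
Product: 9 4,5-dibromo-2-(1,1-dibromo-3,3-dimethoxyprop-1-en-2-yl)aniline
Conditions: Fe powder, NH4Cl, EtOH/H2O, 70 °C
Reagents that add atoms: none
Why: Béchamp-type electron-transfer reduction of the nitro group under near-neutral NH4Cl buffering; vinylic and aryl C–Br bonds are not reduced by iron under these conditions and the acetal is spared because no strong acid is present.

Step 6
Reactants: 9 4,5-dibromo-2-(1,1-dibromo-3,3-dimethoxyprop-1-en-2-yl)aniline
Product: 10 2,5,6-tribromo-3-(dimethoxymethyl)-1H-indole
Conditions: CuI (10 mol %), MeNHCH2CH2NHMe (20 mol %), K3PO4, PhMe, 80 °C, Ar
Reagents that add atoms: none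
Why: K3PO4 and CuI convert the aniline N–H into an amide of monovalent copper, which inserts into the vinylic C–Br bond lying cis to the aryl ring to give a six-membered metallacycle of trivalent copper; reductive elimination then forms N1–C2 and returns monovalent copper. The closest known reaction type is the Ullmann–Goldberg-type intramolecular vinylic amination by which ortho-(gem-dibromovinyl)aniline derivatives are cyclised to 2-bromoindoles, including alkenes derived from ketones. The pyrrole ring closes in a formally 5-endo-trig mode at an sp2 carbon, feasible because the bond is made by reductive elimination from the metallacycle and not by direct nucleophilic attack. No stereocenter is formed. The step needs vinylic over aryl C–Br selectivity: only the gem-dibromoalkene C–Br bond is within reach of the nitrogen-bound copper and it is intrinsically the more reactive one, so the bromines destined for C5 and C6 should stay. It also needs single substitution: after closure the remaining bromine sits on indole C2 with no internal nucleophile, and moderate temperature and dilution keep intermolecular N-arylation slow. Because the alkene is fully substituted there is no vinylic hydrogen, so base-induced loss of HBr to a bromoalkyne cannot compete. The diamine ligand keeps the copper amide in solution and allows turnover at 80 °C.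

Step 7
Reactants: 10 2,5,6-tribromo-3-(dimethoxymethyl)-1H-indole
Product: 12 2,5,6-tribromo-1-methyl-1H-indole-3-carbaldehyde, via N-methyl acetal 11 (not isolated)
Conditions: NaH, MeI, DMF, 0 °C to rt; then 1 M aq HCl, THF, rt
Reagents that add atoms: iodomethane, CI; water, O
Why: SN2 N-alkylation of the indolyl sodium salt, followed in the same flask by specific-acid hydrolysis of the labile indol-3-yl dimethyl acetal, whose oxocarbenium ion is stabilised by N1; keeping the aldehyde masked during the basic stage avoids addition–elimination at the then activated C2–Br bond.

## Compound list

1 | 3,4-dibromoacetophenone | CC(=O)c1ccc(Br)c(Br)c1 | starting material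
2 | 1-(4,5-dibromo-2-nitrophenyl)ethan-1-one | CC(=O)c1cc(Br)c(Br)cc1[N+](=O)[O-] | intermediate
3 | 2-(4,5-dibromo-2-nitrophenyl)-2-oxoacetaldehyde (free arylglyoxal) | O=CC(=O)c1cc(Br)c(Br)cc1[N+](=O)[O-] | intermediate (not isolated)
4 | 1-(4,5-dibromo-2-nitrophenyl)-2,2-dihydroxyethan-1-one | OC(O)C(=O)c1cc(Br)c(Br)cc1[N+](=O)[O-] | intermediate
5 | trimethyl orthoformate | COC(OC)OC | starting material
6 | 1-(4,5-dibromo-2-nitrophenyl)-2,2-dimethoxyethan-1-one | COC(OC)C(=O)c1cc(Br)c(Br)cc1[N+](=O)[O-] | intermediate
7 | carbon tetrabromide | BrC(Br)(Br)Br | starting material
8 | 1,2-dibromo-4-(1,1-dibromo-3,3-dimethoxyprop-1-en-2-yl)-5-nitrobenzene | COC(OC)C(=C(Br)Br)c1cc(Br)c(Br)cc1[N+](=O)[O-] | intermediate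
9 | 4,5-dibromo-2-(1,1-dibromo-3,3-dimethoxyprop-1-en-2-yl)aniline | Nc1cc(Br)c(Br)cc1C(=C(Br)Br)C(OC)OC | intermediate
10 | 2,5,6-tribromo-3-(dimethoxymethyl)-1H-indole | COC(OC)c1c(Br)[nH]c2cc(Br)c(Br)cc12 | intermediate
11 | 2,5,6-tribromo-3-(dimethoxymethyl)-1-methyl-1H-indole | COC(OC)c1c(Br)n(C)c2cc(Br)c(Br)cc12 | intermediate (not isolated)
12 | 2,5,6-tribromo-1-methyl-1H-indole-3-carbaldehyde | Cn1c(Br)c(C=O)c2cc(Br)c(Br)cc21 | target

## Step count and least certain steps

Total step count: 7. Longest linear sequence: 7 steps, from 1 to 12.

**Step 6 (key step).** The most likely failure is slow turnover: the nitrogen of 9 is a weakly acidic, electron-poor primary aniline and the alkene is tetrasubstituted and hindered. Forcing the temperature would then let intermolecular N-arylation at the aryl C–Br bonds compete, and the indol-3-yl acetal can ionise after closure.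
Fallback, from 9 back to 10: the nitrogen is made a better partner for copper. 9 is mesylated (MsCl, pyridine, CH2Cl2) to N-[4,5-dibromo-2-(1,1-dibromo-3,3-dimethoxyprop-1-en-2-yl)phenyl]methanesulfonamide F1. The sulfonamide, the best-precedented nucleophile class for this cyclisation, is closed with CuI, the same diamine and K3PO4 in toluene to 2,5,6-tribromo-3-(dimethoxymethyl)-1-(methylsulfonyl)-1H-indole F2. The sulfonyl group is then removed with Cs2CO3 in THF/MeOH to return 10.

**Step 4.** The most likely failure is sluggish addition of the bulky dibromomethylene phosphorus reagent to a ketone flanked by the ortho-nitroaryl ring and the acetal, so that reagent decomposition outruns olefination.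
Fallback, from 2 back to 8: the olefination is moved to a more electrophilic α-keto ester.
- 2 is oxidised with SeO2 in pyridine to 2-(4,5-dibromo-2-nitrophenyl)-2-oxoacetic acid F3.
- F3 is esterified (MeOH, H2SO4) to methyl 2-(4,5-dibromo-2-nitrophenyl)-2-oxoacetate F4.
- F4 is olefinated with CBr4 and PPh3 in CH2Cl2 at 0 °C to methyl 3,3-dibromo-2-(4,5-dibromo-2-nitrophenyl)prop-2-enoate F5.
- F5 is reduced with i-Bu2AlH at −78 °C to 3,3-dibromo-2-(4,5-dibromo-2-nitrophenyl)prop-2-en-1-ol F6.
- F6 is oxidised with Dess–Martin periodinane to 3,3-dibromo-2-(4,5-dibromo-2-nitrophenyl)prop-2-enal F7.
- F7 is acetalised with 5, MeOH and catalytic TsOH to give 8.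

**Step 1.** The most likely failure is poor regioselectivity: the position meta to acetyl and ortho to the 4-bromine competes with the desired one, and the isomers may be hard to separate.
Fallback, from 1 back to 2: the nitro group is directed by chelation. 1 is converted with MeONH2·HCl and pyridine into (E)-1-(3,4-dibromophenyl)ethan-1-one O-methyl oxime F8. F8 is nitrated at the less hindered ortho C–H bond through a palladacycle (Pd(OAc)2 cat., AgNO2, K2S2O8, 1,2-dichloroethane, 110 °C) to (E)-1-(4,5-dibromo-2-nitrophenyl)ethan-1-one O-methyl oxime F9. The oxime ether is hydrolysed with aqueous HCl in dioxane at reflux to give 2.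

**Step 7.** The most likely failure is ionisation of the acetal before N-alkylation: loss of methoxide from the indolyl anion, or loss of the acetal already during isolation of 10, followed by oligomerisation.
Fallback, from 10 back to 12: the order is reversed. 10 is hydrolysed first with dilute aqueous HCl in THF to the robust 2,5,6-tribromo-1H-indole-3-carbaldehyde F10. Its acidic N–H is then methylated with MeI and K2CO3 in acetone, a non-nucleophilic base system that should leave C2–Br alone, to give 12.

## Further compounds

F1 | step 6 | N-[4,5-dibromo-2-(1,1-dibromo-3,3-dimethoxyprop-1-en-2-yl)phenyl]methanesulfonamide | CS(=O)(=O)Nc1cc(Br)c(Br)cc1C(=C(Br)Br)C(OC)OC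
F2 | step 6 | 2,5,6-tribromo-3-(dimethoxymethyl)-1-(methylsulfonyl)-1H-indole | COC(OC)c1c(Br)n(S(C)(=O)=O)c2cc(Br)c(Br)cc12
F3 | step 4 | 2-(4,5-dibromo-2-nitrophenyl)-2-oxoacetic acid | OC(=O)C(=O)c1cc(Br)c(Br)cc1[N+](=O)[O-]
F4 | step 4 | methyl 2-(4,5-dibromo-2-nitrophenyl)-2-oxoacetate | COC(=O)C(=O)c1cc(Br)c(Br)cc1[N+](=O)[O-]
F5 | step 4 | methyl 3,3-dibromo-2-(4,5-dibromo-2-nitrophenyl)prop-2-enoate | COC(=O)C(=C(Br)Br)c1cc(Br)c(Br)cc1[N+](=O)[O-]
F6 | step 4 | 3,3-dibromo-2-(4,5-dibromo-2-nitrophenyl)prop-2-en-1-ol | OCC(=C(Br)Br)c1cc(Br)c(Br)cc1[N+](=O)[O-]
F7 | step 4 | 3,3-dibromo-2-(4,5-dibromo-2-nitrophenyl)prop-2-enal | O=CC(=C(Br)Br)c1cc(Br)c(Br)cc1[N+](=O)[O-]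
F8 | step 1 | (E)-1-(3,4-dibromophenyl)ethan-1-one O-methyl oxime | CO/N=C(\C)c1ccc(Br)c(Br)c1
F9 | step 1 | (E)-1-(4,5-dibromo-2-nitrophenyl)ethan-1-one O-methyl oxime | CO/N=C(\C)c1cc(Br)c(Br)cc1[N+](=O)[O-]
F10 | step 7 | 2,5,6-tribromo-1H-indole-3-carbaldehyde | O=Cc1c(Br)[nH]c2cc(Br)c(Br)cc12
A1 | alternative 1 | N-(but-3-yn-1-yl)-N-ethynyl-4-methylbenzenesulfonamide | Cc1ccc(cc1)S(=O)(=O)N(C#C)CCC#C
A2 | alternative 1 | bis(trimethylsilyl)acetylene | C[Si](C)(C)C#C[Si](C)(C)C
A3 | alternative 1 | 1-tosyl-5,6-bis(trimethylsilyl)indoline | Cc1ccc(cc1)S(=O)(=O)N1CCc2cc([Si](C)(C)C)c([Si](C)(C)C)cc21
A4 | alternative 1 | 5,6-dibromo-1-tosylindoline | Cc1ccc(cc1)S(=O)(=O)N1CCc2cc(Br)c(Br)cc21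
A5 | alternative 2 | 3-[(E)-2-bromovinyl]-2-(2,2-dibromovinyl)-1-methylpyrrole | Cn1ccc(/C=C/Br)c1C=C(Br)Br
A6 | alternative 2 | 5,6,6-tribromo-1-methyl-5,6-dihydroindole (racemic) | CN1C=CC2=CC(Br)C(Br)(Br)C=C12
A7 | alternative 2 | 5,6-dibromo-1-methylindole | Cn1ccc2cc(Br)c(Br)cc21
A8 | alternative 3 | 3,4-dibromo-N-methylaniline | CNc1ccc(Br)c(Br)c1
A9 | alternative 3 | (E)-3-[(3,4-dibromophenyl)(methyl)amino]prop-2-enal | O=C/C=C/N(C)c1ccc(Br)c(Br)c1
A10 | alternative 3 | 5,6-dibromo-1-methylindole-3-carbaldehyde | Cn1cc(C=O)c2cc(Br)c(Br)cc21
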